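**Retrosynthetic overview**

1. The target is numbered as 2-methoxy-6,7-dimethyl-8-(2,4,5-trimethoxyphenyl)naphthalene-1,4-dione, with ring A = C1–C4/C4a/C8a (quinone) and ring B = C4a/C5–C8/C8a. The quinone is unmasked last by oxidative demethylation of a 1,2,4-trimethoxy ring A, and the C7 methyl group comes from a C7 bromide by Negishi coupling.
2. The strategy rests on one feature of ring B: C7 lies between the methyl-bearing C6 and the aryl-bearing C8. Removing C7 leaves the C6=C8 double bond of a 3-aryl-2-methylindene fused to ring A, so ring B is made by inserting one carbon (dibromocarbene) into that bond and letting the dibromocyclopropane open to the 7-bromonaphthalene.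
3. The indene comes from 4,6,7-trimethoxy-2-methylindan-1-one by addition of ArCeCl2 (Ar = 2,4,5-trimethoxyphenyl) and dehydration, so the aryl–C8 bond is made by carbonyl addition and not by a hindered biaryl coupling.
4. The indanone comes from 2,4,5-trimethoxybenzaldehyde by Horner–Wadsworth–Emmons olefination, hydrogenation and Friedel–Crafts ring closure.
5. Ring order: ring A is bought as the arene, then the five-membered carbocycle is closed, then ring B is formed by ring expansion, then ring A is oxidized to the quinone.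

Key step: step 5

Assumption: the target SMILES defines no stereo element, so the hindered C8–aryl axis is treated as racemic; the stereocenters formed in steps 2, 4 and 5 are transient and need no control.

**Route**

Step 1
Reactants: 1 2,4,5-trimethoxybenzaldehyde; 2 triethyl 2-phosphonopropionate
Product: 4 (E)-2-methyl-3-(2,4,5-trimethoxyphenyl)prop-2-enoic acid, via ethyl ester 3 (not isolated)
Conditions: NaH, THF, 0 °C to rt; then NaOH, H2O/MeOH, 60 °C; aq HCl work-up
Reagents that add atoms: sodium hydroxide, [Na+].[OH-]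
Why: Horner–Wadsworth–Emmons olefination of the aldehyde by the sodium salt of the α-methyl phosphonate gives the (E)-trisubstituted acrylate 3, which aqueous NaOH saponifies in the same flask; the alkene geometry does not matter because step 2 saturates it.

Step 2
Reactants: 4 (E)-2-methyl-3-(2,4,5-trimethoxyphenyl)prop-2-enoic acid
Product: 5 2-methyl-3-(2,4,5-trimethoxyphenyl)propanoic acid (racemic)
Conditions: H2 (1 atm), 10% Pd/C, EtOAc/MeOH, rt
Reagents that add atoms: none
Why: Heterogeneous catalytic hydrogenation reduces the conjugated trisubstituted C=C without touching the arene or the acid; the new α-stereocenter is formed racemic and is of no consequence because this carbon becomes sp2 again in step 4.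

Step 3
Reactants: 5 2-methyl-3-(2,4,5-trimethoxyphenyl)propanoic acid
Product: 6 4,6,7-trimethoxy-2-methylindan-1-one (racemic)
Conditions: P2O5/MeSO3H (1:10 w/w), rt to 40 °C
Reagents that add atoms: none
Why: Intramolecular Friedel–Crafts acylation: the only ring carbon that the three-carbon acid chain can reach is the free position ortho to it, which is activated by the adjacent methoxy group, so the five-membered aryl ketone should form as one regioisomer.

Step 4
Reactants: 6 4,6,7-trimethoxy-2-methylindan-1-one; 7 1-bromo-2,4,5-trimethoxybenzene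
Product: 11 4,5,7-trimethoxy-2-methyl-3-(2,4,5-trimethoxyphenyl)-1H-indene, via 2,4,5-trimethoxyphenyllithium 8 (not isolated), via arylcerium dichloride 9 (not isolated), via tertiary indanol 10 (not isolated)
Conditions: 7, n-BuLi, THF, −78 °C; anhydrous CeCl3, −78 °C; then 6, −78 to 0 °C; aq HCl; then p-TsOH·H2O (cat.), toluene, 60 °C
Reagents that add atoms: none
Why: Bromine–lithium exchange and transmetalation give the weakly basic, strongly nucleophilic aryl cerium reagent 9, whose 1,2-addition to the hindered, enolizable ketone outruns α-deprotonation, and acid-catalyzed E1 dehydration of the doubly benzylic tertiary alcohol 10 can only run toward C2, which gives the tetrasubstituted indene double bond.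

Step 5
Reactants: 11 4,5,7-trimethoxy-2-methyl-3-(2,4,5-trimethoxyphenyl)-1H-indene; 12 bromoform
Product: 14 2-bromo-5,7,8-trimethoxy-3-methyl-1-(2,4,5-trimethoxyphenyl)naphthalene, via dibromocyclopropane adduct 13 (not isolated)
Conditions: CHBr3, KOtBu (excess), toluene/hexane, −20 °C to rt, then 60 °C
Reagents that add atoms: none
Why: KOtBu effects α-elimination of HBr from bromoform, and the resulting electrophilic dibromocarbene adds in a concerted [2+1] cycloaddition to the electron-rich tetrasubstituted styrene-type C6=C8 bond of 11 (target numbering), forming C6–C7 and C7–C8 in the cis-fused dibromocyclopropane 13. Ring B is then closed by ring expansion and not by cyclization: the bromide endo to the five-membered ring ionizes in concert with disrotatory two-electron electrocyclic opening of the old C6–C8 bond, the developing allylic positive charge at C8 being stabilized by both aryl rings, and loss of HBr through a C5 proton aromatizes the new six-membered ring. The closest known reaction type is the dihalocarbene ring expansion of indenes to 2-halonaphthalenes. No stereocenter survives, since the two of 13 become sp2 carbons. The selectivity needed is attack of the carbene on the one alkene and not on the methoxyarenes, which the much higher nucleophilicity of a tetrasubstituted aryl alkene toward dihalocarbenes secures, and with two bromines on the carbene one is always endo, so the opening cannot be blocked. A base-induced shift of the indene double bond before cycloaddition would only exchange Br and CH3 between C6 and C7, and step 6 removes that difference.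

Step 6
Reactants: 14 2-bromo-5,7,8-trimethoxy-3-methyl-1-(2,4,5-trimethoxyphenyl)naphthalene
Product: 15 5,7,8-trimethoxy-2,3-dimethyl-1-(2,4,5-trimethoxyphenyl)naphthalene
Conditions: MeZnCl (THF solution), Pd(OAc)2 (cat.), 2-dicyclohexylphosphino-2′,6′-dimethoxybiphenyl (cat.), THF, 65 °C
Reagents that add atoms: methylzinc chloride, C[Zn]Cl
Why: Negishi cross-coupling: zerovalent palladium formed from Pd(OAc)2 and the bulky biaryl phosphine inserts into the di-ortho-substituted C–Br bond, MeZnCl transmetalates and reductive elimination forms the C–CH3 bond, with no β-hydrogen on the methyl group to divert the intermediate; the methoxyarenes are inert.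

Step 7
Reactants: 15 5,7,8-trimethoxy-2,3-dimethyl-1-(2,4,5-trimethoxyphenyl)naphthalene
Product: 16 2-methoxy-6,7-dimethyl-8-(2,4,5-trimethoxyphenyl)naphthalene-1,4-dione
Conditions: (NH4)2Ce(NO3)6 (2.1 equiv, slow addition), MeCN/H2O, 0 °C
Reagents that add atoms: water, O
Why: Oxidative demethylation by (NH4)2Ce(NO3)6: single-electron oxidation takes place at the π system of lowest oxidation potential, the 5,7,8-trimethoxynaphthalene, water adds at the para-related C5 and C8 (numbering of 15) with loss of two methanol molecules, and the para-quinone keeps the C7 methoxy group as a vinylogous ester, while slow addition of close to two equivalents at 0 °C should spare the less easily oxidized pendant trimethoxyphenyl ring.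

**Compound list**

1 | 2,4,5-trimethoxybenzaldehyde | COc1cc(OC)c(OC)cc1C=O | starting material
2 | triethyl 2-phosphonopropionate | CCOC(=O)C(C)P(=O)(OCC)OCC | starting material
3 | ethyl (E)-2-methyl-3-(2,4,5-trimethoxyphenyl)prop-2-enoate (not isolated) | CCOC(=O)/C(C)=C/c1cc(OC)c(OC)cc1OC | intermediate
4 | (E)-2-methyl-3-(2,4,5-trimethoxyphenyl)prop-2-enoic acid | OC(=O)/C(C)=C/c1cc(OC)c(OC)cc1OC | intermediate
5 | 2-methyl-3-(2,4,5-trimethoxyphenyl)propanoic acid (racemic) | OC(=O)C(C)Cc1cc(OC)c(OC)cc1OC | intermediate
6 | 4,6,7-trimethoxy-2-methylindan-1-one (racemic) | O=C1C(C)Cc2c1c(OC)c(OC)cc2OC | intermediate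
7 | 1-bromo-2,4,5-trimethoxybenzene | COc1cc(OC)c(Br)cc1OC | starting material
8 | 2,4,5-trimethoxyphenyllithium (not isolated) | [Li]c1cc(OC)c(OC)cc1OC | intermediate
9 | (2,4,5-trimethoxyphenyl)cerium dichloride (not isolated) | Cl[Ce](Cl)c1cc(OC)c(OC)cc1OC | intermediate
10 | 4,6,7-trimethoxy-2-methyl-1-(2,4,5-trimethoxyphenyl)indan-1-ol (racemic diastereomer mixture, not isolated) | COc1cc(OC)c2c(c1OC)C(O)(c1cc(OC)c(OC)cc1OC)C(C)C2 | intermediate
11 | 4,5,7-trimethoxy-2-methyl-3-(2,4,5-trimethoxyphenyl)-1H-indene | COc1cc(OC)c2c(c1OC)C(-c1cc(OC)c(OC)cc1OC)=C(C)C2 | intermediate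
12 | bromoform | BrC(Br)Br | starting material
13 | 1,1-dibromo-2,3,5-trimethoxy-6a-methyl-1a-(2,4,5-trimethoxyphenyl)-1,1a,6,6a-tetrahydrocyclopropa[a]indene (racemic, cis-fused, not isolated) | COc1cc(OC)c2c(c1OC)C1(c3cc(OC)c(OC)cc3OC)C(C)(C2)C1(Br)Br | intermediate
14 | 2-bromo-5,7,8-trimethoxy-3-methyl-1-(2,4,5-trimethoxyphenyl)naphthalene | COc1cc(OC)c2cc(C)c(Br)c(-c3cc(OC)c(OC)cc3OC)c2c1OC | intermediate
15 | 5,7,8-trimethoxy-2,3-dimethyl-1-(2,4,5-trimethoxyphenyl)naphthalene | COc1cc(OC)c2cc(C)c(C)c(-c3cc(OC)c(OC)cc3OC)c2c1OC | intermediate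
16 | 2-methoxy-6,7-dimethyl-8-(2,4,5-trimethoxyphenyl)naphthalene-1,4-dione | COC1=CC(=O)c2cc(C)c(C)c(-c3cc(OC)c(OC)cc3OC)c2C1=O | target

**Step count and risks**

Total step count: 7. Longest linear sequence: 7 steps (from 1 to 16); compounds 2, 7 and 12 are bought and enter directly.

Steps most likely to fail:

1. Step 5 (key step). The [2+1] addition to the hindered tetrasubstituted double bond may be slow. Decomposition of the carbene, a second carbene addition to the electron-rich ring A of the product, or deprotonation of the indene CH2 by KOtBu could then take over.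
Fallback: a Haworth-type construction of ring B as a six-membered ketone, which needs no carbene. It sets out from bromide 7 and comes back to the route at 15. Aryllithium 8, made as in step 4, is added at −78 °C to commercial 2,3-dimethylsuccinic anhydride (isomer mixture, inverse addition, THF) to give 2,3-dimethyl-4-oxo-4-(2,4,5-trimethoxyphenyl)butanoic acid F1. The diastereomer mixture is of no consequence. Ionic hydrogenation (Et3SiH, CF3CO2H, rt) removes the benzylic carbonyl to give 2,3-dimethyl-4-(2,4,5-trimethoxyphenyl)butanoic acid F2. P2O5/MeSO3H closes ring B as 5,7,8-trimethoxy-2,3-dimethyl-3,4-dihydronaphthalen-1(2H)-one F3. Reagent 9, made from 7 as in step 4, adds to give 5,7,8-trimethoxy-2,3-dimethyl-1-(2,4,5-trimethoxyphenyl)-1,2,3,4-tetrahydronaphthalen-1-ol F4. p-TsOH in toluene dehydrates this to 5,6,8-trimethoxy-2,3-dimethyl-4-(2,4,5-trimethoxyphenyl)-1,2-dihydronaphthalene F5. Dehydrogenation with DDQ (toluene, 80 °C) should then give 15, which enters step 7.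

2. Step 7. Electron transfer from the pendant 2,4,5-trimethoxyphenyl ring, itself a para-dimethoxyarene, may compete with that from ring A. Demethylation across the C7/C8 pair instead of the C5/C8 pair would lead to the ortho-quinone.
Fallback: replace the oxidative demethylation by oxidation of a free naphthol, which the pendant ring cannot undergo. It sets out from indanone 6 and comes back at target 16. BCl3 (CH2Cl2, −78 to 0 °C) should cleave only the methyl ether next to the carbonyl through a boron chelate, giving 7-hydroxy-4,6-dimethoxy-2-methylindan-1-one F6. BnBr/K2CO3 (DMF) gives 7-(benzyloxy)-4,6-dimethoxy-2-methylindan-1-one F7. Under the conditions of step 4, F7 gives 7-(benzyloxy)-4,6-dimethoxy-2-methyl-1-(2,4,5-trimethoxyphenyl)indan-1-ol F8 and from it 4-(benzyloxy)-5,7-dimethoxy-2-methyl-3-(2,4,5-trimethoxyphenyl)-1H-indene F9. Under the conditions of step 5, the adduct 2-(benzyloxy)-1,1-dibromo-3,5-dimethoxy-6a-methyl-1a-(2,4,5-trimethoxyphenyl)-1,1a,6,6a-tetrahydrocyclopropa[a]indene F10 opens to 8-(benzyloxy)-2-bromo-5,7-dimethoxy-3-methyl-1-(2,4,5-trimethoxyphenyl)naphthalene F11. Under the conditions of step 6, this gives 8-(benzyloxy)-5,7-dimethoxy-2,3-dimethyl-1-(2,4,5-trimethoxyphenyl)naphthalene F12. Hydrogenolysis (H2, 10% Pd/C, EtOAc) frees 2,4-dimethoxy-6,7-dimethyl-8-(2,4,5-trimethoxyphenyl)naphthalen-1-ol F13. PhI(OAc)2 in MeCN/H2O at 0 °C should oxidize this para-methoxynaphthol to the para-quinone 16 with loss of methanol, the non-phenolic trimethoxyphenyl ring being inert to this reagent.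

3. Step 4. The aryl metal reagent may deprotonate the α-methine of the ketone instead of adding to the carbonyl, which is shielded by the peri methoxy group and the α-methyl group, so that the ketone is returned.
Fallback: make the aryl–C8 bond by cross-coupling of an enol triflate. It sets out from indanone 6 and comes back at indene 11. KN(SiMe3)2 and PhNTf2 (THF, −78 °C) give 4,5,7-trimethoxy-2-methyl-1H-inden-3-yl trifluoromethanesulfonate F14; the ketone has only one α-carbon, so only one enol triflate can form. Suzuki–Miyaura coupling with commercial 2,4,5-trimethoxyphenylboronic acid (Pd(OAc)2, 2-dicyclohexylphosphino-2′,6′-dimethoxybiphenyl, K3PO4, toluene/H2O, 80 °C) should give 11.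

**Further compounds**

F1 | step 5 | 2,3-dimethyl-4-oxo-4-(2,4,5-trimethoxyphenyl)butanoic acid | OC(=O)C(C)C(C)C(=O)c1cc(OC)c(OC)cc1OC
F2 | step 5 | 2,3-dimethyl-4-(2,4,5-trimethoxyphenyl)butanoic acid | OC(=O)C(C)C(C)Cc1cc(OC)c(OC)cc1OC
F3 | step 5 | 5,7,8-trimethoxy-2,3-dimethyl-3,4-dihydronaphthalen-1(2H)-one | O=C1C(C)C(C)Cc2c1c(OC)c(OC)cc2OC
F4 | step 5 | 5,7,8-trimethoxy-2,3-dimethyl-1-(2,4,5-trimethoxyphenyl)-1,2,3,4-tetrahydronaphthalen-1-ol | COc1cc(OC)c2c(c1OC)C(O)(c1cc(OC)c(OC)cc1OC)C(C)C(C)C2
F5 | step 5 | 5,6,8-trimethoxy-2,3-dimethyl-4-(2,4,5-trimethoxyphenyl)-1,2-dihydronaphthalene | COc1cc(OC)c2c(c1OC)C(c1cc(OC)c(OC)cc1OC)=C(C)C(C)C2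
F6 | step 7 | 7-hydroxy-4,6-dimethoxy-2-methylindan-1-one | O=C1C(C)Cc2c1c(O)c(OC)cc2OC
F7 | step 7 | 7-(benzyloxy)-4,6-dimethoxy-2-methylindan-1-one | O=C1C(C)Cc2c1c(OCc1ccccc1)c(OC)cc2OC
F8 | step 7 | 7-(benzyloxy)-4,6-dimethoxy-2-methyl-1-(2,4,5-trimethoxyphenyl)indan-1-ol | COc1cc(OC)c2c(c1OCc1ccccc1)C(O)(c1cc(OC)c(OC)cc1OC)C(C)C2
F9 | step 7 | 4-(benzyloxy)-5,7-dimethoxy-2-methyl-3-(2,4,5-trimethoxyphenyl)-1H-indene | COc1cc(OC)c2c(c1OCc1ccccc1)C(c1cc(OC)c(OC)cc1OC)=C(C)C2
F10 | step 7 | 2-(benzyloxy)-1,1-dibromo-3,5-dimethoxy-6a-methyl-1a-(2,4,5-trimethoxyphenyl)-1,1a,6,6a-tetrahydrocyclopropa[a]indene | COc1cc(OC)c2c(c1OCc1ccccc1)C1(c3cc(OC)c(OC)cc3OC)C(C)(C2)C1(Br)Br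
F11 | step 7 | 8-(benzyloxy)-2-bromo-5,7-dimethoxy-3-methyl-1-(2,4,5-trimethoxyphenyl)naphthalene | COc1cc(OC)c2cc(C)c(Br)c(-c3cc(OC)c(OC)cc3OC)c2c1OCc1ccccc1
F12 | step 7 | 8-(benzyloxy)-5,7-dimethoxy-2,3-dimethyl-1-(2,4,5-trimethoxyphenyl)naphthalene | COc1cc(OC)c2cc(C)c(C)c(-c3cc(OC)c(OC)cc3OC)c2c1OCc1ccccc1
F13 | step 7 | 2,4-dimethoxy-6,7-dimethyl-8-(2,4,5-trimethoxyphenyl)naphthalen-1-ol | COc1cc(OC)c2cc(C)c(C)c(-c3cc(OC)c(OC)cc3OC)c2c1O
F14 | step 4 | 4,5,7-trimethoxy-2-methyl-1H-inden-3-yl trifluoromethanesulfonate | COc1cc(OC)c2c(c1OC)C(OS(=O)(=O)C(F)(F)F)=C(C)C2
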